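The 5 questions below ask for one ranking and 4 percentages, each a share of target against homo product, and here is what is known.

    substrate + reagent → open intermediate (k1 = 90 M⁻¹ s⁻¹)
    reagent + partner → second intermediate (k2 = 220 M⁻¹ s⁻¹)
    open intermediate + second intermediate → target (k3 = 2900 M⁻¹ s⁻¹)
    2 open intermediate → homo product (k4 = 1200 M⁻¹ s⁻¹)
    partner → decomposed reagent (k5 = 0.19 s⁻¹)
    substrate + second intermediate → side product (k6 = 4100 M⁻¹ s⁻¹)

| setting | cedar | alder | larch | elm |
|---|---|---|---|---|
| substrate | 0.50 mM | 0.50 mM | 0.50 mM (fed, over 5.0 s) | 0.50 mM (fed, over 1.2 s) |
| partner | 0.750 mM | 0.750 mM | 0.750 mM | 0.750 mM |
| reagent | 1.50 mM | 1.50 mM (fed, over 5.0 s) | 1.50 mM | 1.50 mM |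
| time | 8.0 s | 8.0 s | 8.0 s | 8.0 s |
| remark | everything together at the start | all else is in the flask from the start; the feed brings no volume worth counting | all else is in the flask from the start; the feed brings no volume worth counting | all else is in the flask from the start; the feed brings no volume worth counting |

- the flask with the highest share of target in target plus homo product ("all alike" if they lie within 1.5 percentage points) (cedar / alder / larch / elm / all alike)
- share of target in target plus homo product at the end, cedar
- share of target in target plus homo product at the end, alder
- share of target in target plus homo product at the end, larch
- share of target in target plus homo product at the end, elm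

- percentages count the substrate that a species holds: one homo product counts as two
- where a step has two of a species, its rate is k times that concentration squared, and two are used at each turn
- run time (cedar): 8.0 s

I began at the branch point, where open intermediate partitions between coupling and homocoupling. Counted in substrate, the selectivity factor per unit of concentration ratio is 2900 M⁻¹ s⁻¹ over twice 1200 M⁻¹ s⁻¹, or 1.21. Target therefore forms faster than homo product wherever c(second intermediate) times this factor exceeds c(open intermediate). So I needed plenty of second intermediate at the moment open intermediate appears.

Next I froze reagent and partner at their charges. Second intermediate is then made at 0.247 mM s⁻¹, which is faster than larch receives substrate, at 0.100 mM s⁻¹. I call the ratio of making rate to feed rate the cover, 2.47 for larch. Elm's quicker feed gives 0.594. Cedar and alder have their substrate in at the start, so I scored them zero, and the cover cannot part those two.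

My doubt was the freeze itself. With reagent frozen, partner's lifetime is 1.92 s against the feed's 5.0 s, so the cover overstates the late part of larch's feed. Yet on the same freeze, partner's split between its two steps reckons to 0.476 mM of second intermediate against 0.50 mM of substrate, and the scheme gives second intermediate no first-order loss of its own, so what forms early can wait for substrate. A second doubt was that surplus second intermediate diverts substrate to side product, with 4100 M⁻¹ s⁻¹ above 2900 M⁻¹ s⁻¹. The share asked does not count side product, but that step spends second intermediate too, so this doubt stayed open. My ranking by cover put larch on top, and I committed to no percentages.

The forecast chose elm, giving cedar 62%, alder 30%, larch 56% and elm 64%, and it set larch back on the ground that “the long feed (larch) outlasts the partner and leaves late substrate with nothing to couple to”. There my ranking and the forecast parted.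

The simulation gave larch as the highest: cedar 59.3%, alder 36.4%, larch 81.2%, elm 62.1%.

In larch, with its cover of 2.47, substrate at 1.27 s went to side product 6.4 times as fast as it opened. At 8.00 s, larch held 0.0339 mM of second intermediate beside 0.0318 mM of open intermediate, and c(second intermediate) times the selectivity factor stood above c(open intermediate). For the neighbour of larch with 0.19 mM of partner, the cover is 0.627, below one, so I expected substrate to outrun second intermediate. The computed share there was 13.8%, with 42.1% of the charged substrate still unreacted.

All constants are assumed; no experiment stands behind them.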